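The earlier runs and the new flask come from a simulation on assumed constants, noise included.

Substrate, target and over-reaction product together hold the substrate charged: teal at 10.0 min reads 0%, 89.9% and 10.1%. The catalyst comes back from each step, so for your quick number we can simply count turnovers.

| flask | substrate | partner | catalyst | remark | time |
|---|---|---|---|---|---|
| teal | 34 mM | 1.5 equiv | 0.5 mol% | run made earlier |  |
| red | 23 mM | 1.5 equiv | 0.5 mol% | run made earlier |  |
| amber | 51 mM | 1.5 equiv | 0.5 mol% | run made earlier |  |
| green | 34 mM | 1.5 equiv | 0.75 mol% | run made earlier |  |
| maple | 34 mM | 1.50 equiv | 0.5 mol% | everything together at the start | 15 min |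
| birch | 34 mM | 1.50 equiv (fed, over 12 min) | 0.5 mol% | all else is in the flask from the start; the feed brings no volume worth counting | 15 min |
| elm | 34 mM (fed, over 12 min) | 1.50 equiv | 0.5 mol% | all else is in the flask from the start; the feed brings no volume worth counting | 15 min |
| alder | 34 mM | 1.50 equiv (in portions, 4, over 12 min) | 0.5 mol% | first portion at the start, last at 12 min | 15 min |

| run | time / min | over-reaction product / % | target / % | substrate / % |
|---|---|---|---|---|
| teal | 1.00 | 1.7 | 89.3 | 9.3 |
| teal | 3.00 | 3.7 | 94.0 | 1.1 |
| teal | 6.00 | 6.9 | 92.9 | 0.5 |
| teal | 10.0 | 10.1 | 89.9 | 0 |
| red | 5.00 | 3.4 | 94.5 | 2.7 |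
| red | 10.0 | 4.6 | 94.2 | 0.2 |
| red | 15.0 | 6.6 | 92.8 | 1.0 |
| red | 20.0 | 8.8 | 91.3 | 0 |
| amber | 5.00 | 12.3 | 88.2 | 0 |
| amber | 10.0 | 19.2 | 81.4 | 0.3 |
| amber | 15.0 | 24.1 | 76.5 | 0 |
| amber | 20.0 | 28.6 | 72.2 | 0.1 |
| green | 5.00 | 8.1 | 90.8 | 0 |
| green | 10.0 | 14.0 | 85.9 | 0 |
| green | 15.0 | 19.2 | 81.1 | 0.3 |
| green | 20.0 | 23.0 | 78.1 | 0 |

(readings scatter by 0.5 percentage points)

- what was read earlier has a scatter of 0.5 percentage points, one standard deviation
- what may be going on: partner + catalyst + target -> catalyst + over-reaction product; partner <-> dormant form; substrate + partner + catalyst -> catalyst + target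

- the flask with the highest amount of over-reaction product, in percent of the substrate charged ("all alike" if they lie within 1.5 percentage points) (maple / birch / elm / alder / all alike)
- final over-reaction product, as a percentage of the substrate charged, in maple
- final over-reaction product, as a percentage of the substrate charged, in birch
- final over-reaction product, as a percentage of the substrate charged, in elm
- final over-reaction product, as a percentage of the substrate charged, in alder

Each substrate takes one equivalent of partner, and in teal substrate is down to 1.1% by 3.00 min. From then to 10.0 min, over-reaction product grows by 6.4 percentage points, which on 0.5 mol% of catalyst is 1.83 /min. We call this the over-reaction clock: over-reaction turnovers per catalyst per minute, with target near full strength and partner charged beyond one equivalent.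

We multiply the clock by the catalyst loading and by the minutes it runs. Maple runs for 15 min, which gives 13.7%. Birch has been charged one equivalent of partner at 8.00 min, and alder's portions pass that charge at the same time, so we count 7.00 min for each, which gives 6.40%. In elm target climbs through the feed, so we count half of 12 min plus the 3.00 min after it, which makes 9.00 min and 8.23%. Our call is therefore maple above elm.

Your hunch, the forecast, gives maple 13.8%, birch 8%, elm 15% and alder 7.5%. It names elm as highest, since “the rate order above 1 in concentration favours elm”. We part from it on which flask stands highest.

The flasks give maple 13.7%, birch 6.93%, elm 10.8% and alder 5.96%, so maple stands highest.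

    partner + catalyst + target → catalyst + over-reaction product (k = 110 /M²/s)
    partner ⇌ dormant form (K = 0.720, k = 0.00430 /s)
    substrate + partner + catalyst → catalyst + target (k = 9900 /M²/s)

In maple, with concentrations as charged, substrate has a half-life of 0.13 min by its step and target one of 12 min by the over-reaction, and the rate constants give a selectivity factor of 90.0. After its feed ends, birch makes over-reaction product at 2.01 /min per catalyst, against the clock's 1.83 /min. One more flask, like alder but charged with 0.380 equiv of partner, never reaches one equivalent charged, so the clock counts no minutes for it, and at 15.0 min it holds over-reaction product 0.104%.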